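## Structural features

Gancaonin H (19, C25H24O6) is an isoflavone without any stereocentre: benzene ring A and 4-pyranone ring C share the C4a–C8a bond, and aryl ring B is attached to C3 of ring C through the C3–C1' bond. Ring A carries hydroxyls at C5 and C7 and a 3-methylbut-2-enyl (prenyl) group at C6 between them, while C8 is unsubstituted. Ring B is a catechol whose O4' and C5' are tied into a 2,2-dimethyl-2H-pyran (ring D), so rings B and D form an 8-hydroxy-2,2-dimethyl-2H-chromen-6-yl unit with a free hydroxyl at C3'. The fragile groups are the prenyl olefin flanked by two phenols (acid closes it onto O5 or O7; halogens, peracids and hydrogenation attack it), the styrene-type olefin of ring D, the C2 position of ring C (opened by hard nucleophiles) and three oxidisable phenols. The real difficulty is regiochemical: the prenyl group must sit at C6 and not at C8, two positions that hardly differ once ring C exists, and on ring B the correct one of two nearly equal catechol oxygens must enter ring D. The feature that the key step exploits is that C6 is para to C8a. When the C4–C4a bond is taken away, the remaining aryloxy ring (C4a, C5, C6, C7, C8, C8a with O1, O5, O7 and the prenyl group) has a mirror plane through C6 and C8a, so C4a and C8 are equivalent. Ring C is therefore closed at carbon (C4–C4a) instead of at O1, on a precursor in which every other atom of the target is already in place.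

## Logic of the disconnections

**19 ⇒ 18.** The three phenolic O–H bonds (O5, O7, O3') are masked as methoxymethyl acetals. These groups are needed earlier as directing groups on ring A and keep the phenols out of the cationic ring closure. There is no gain in skeleton. The forward step must be an acid treatment mild enough not to close the prenyl group onto O5 or O7 or to add to the olefin of ring D.

**18 ⇒ 15 (key).** The C4–C4a bond is cut, which opens ring C to a 2-aryl-3-aryloxyacrylic acid. The cut is made here because the aryloxy ring of 15 is mirror-symmetric, so the carbon that becomes C4a and the one that becomes C8 are indistinguishable, and a 6-prenyl versus 8-prenyl choice cannot arise. The gain is the loss of a ring and of the whole regiochemical problem of ring A. 15 is an open diaryl enol ether made from two simple halves. The forward step needs an acyl electrophile mild enough for a prenyl group, a chromene and three acetals, and a way for the more stable E geometry to reach the ring.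

**15 ⇒ 14 ⇒ 6 + 13.** After an ester-to-acid change, the O1–C2 bond (aryl oxygen to vinyl carbon) is cut. C2 is the β-carbon of an acrylate and is electrophilic when it carries a leaving group, and 6 is the symmetric phenol. The two halves are thus joined by a C–O bond and not by a C–C coupling. The forward step needs O-attack (not C-attack) by an electron-rich phenoxide and an ester hydrolysis that does not expel the aryloxide.

**13 ⇒ 12 ⇒ 11.** After a sulfonylation, the C2–C3 and C3–C1' bonds are cut, and ring B is reattached to the carbon that becomes C2. A diazoacetate reagent supplies C3 and C4 in one operation and moves ring B from C2 to C3, so ring B can enter as an aldehyde. The gain is three carbons of ring C in one step. The forward step needs aryl migration to beat hydride migration, which the para oxygen of ring B favours.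

**11 ⇒ 10 ⇒ 8 ⇒ 7.** After the O3' acetal, ring D is cut at the bond between C5' and its olefinic carbon and at the O4'–CMe2 bond. An aryl propargyl ether rearrangement builds ring D at the only free position ortho to O4'. In 7 the 4-hydroxyl (para to the formyl group) is the more acidic one, so it alone is alkylated. The forward steps need mono-alkylation and a thermal cascade.

**6 ⇒ 4 (through 5).** The C8a–O1 bond is cut back to a C–H bond. The only C–H of 4 that has no ortho substituent is the one para to the prenyl group, so a sterically governed C–H borylation and oxidation gives the symmetric phenol without differentiating three oxygens of a phloroglucinol. The forward step must tolerate a trisubstituted olefin.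

**4 ⇒ 2 (through 3) ⇒ 1.** The aryl–CH2 bond of the prenyl group is cut, then the two acetal O–CH2 bonds. The position between the two acetal oxygens of 2 is the one that directed lithiation addresses, so the prenyl group is fixed between O5 and O7 from the start. The forward step needs alkylation of a prenyl halide at its primary carbon.

## Other disconnections considered

Alternative 1: The first idea is to cut C3–C1' and join the two aryl units by a Suzuki–Miyaura coupling of 3-iodochromone A1 with the ring B pinacol boronate A2 under a zerovalent palladium catalyst such as Pd(PPh3)4. The coupling settles one bond only and leaves the ring A problem untouched. A1 would have to come from acetophenone A3, whose prenyl regiochemistry must be set separately, by condensation with a formamide acetal and iodine-induced ring closure, in which iodine meets the prenyl olefin. A2 needs a halide on ring B, for which no entry as selective as the one from 7 exists. The chosen plan needs no aryl halide, no boron on ring B and no electrophilic halogen next to the olefins.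

Alternative 2: The classical isoflavone route cuts O1–C2 and C2–C3 after an intermolecular C-acylation. 2-Prenylphloroglucinol A4 and arylacetic acid A5 would give deoxybenzoin A6 (Friedel–Crafts or Houben–Hoesch conditions), and a one-carbon unit would then be inserted with closure at oxygen. In A6 the two hydroxyls ortho to the ketone are different (one next to the prenyl group, one next to hydrogen) and both can close, so the target and its 8-prenyl isomer A7 are both expected. The acylation also needs a strong Lewis acid in the presence of a free prenyl group and a chromene. Differentiated protection could repair this, but only at the cost of more steps than the symmetric precursor of the chosen plan.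

Alternative 3: A biomimetic route forms C3–C1' by an oxidative 1,2-aryl shift. Chalcone A8 (from A3 and 11) would be treated with Tl(NO3)3 in methanol (trivalent thallium) or PhI(OAc)2 to give the rearranged dimethyl acetal A9, which would then be cyclised. These electrophilic oxidants are expected to attack the electron-rich prenyl and chromene olefins at least as readily as the enone. Ring A regiochemistry must again be secured in A3. The chosen plan contains no oxidant after the phenol is made.

Key step: step 11

Remark: compounds 12 to 17 contain a C=C bond whose geometry disappears in ring C; each is drawn as the isomer expected to predominate, and either isomer serves.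

## Steps

Step 1
Reactants: 1 resorcinol
Product: 2 1,3-bis(methoxymethoxy)benzene
Conditions: NaH, MOMCl, DMF, 0 °C → rt
Reagents that add atoms: chloromethyl methyl ether, COCCl
Why: Williamson-type O-alkylation of both phenoxides by the reactive α-chloro ether; the acetals later direct lithiation and survive base and organometallics.

Step 2
Reactants: 2 1,3-bis(methoxymethoxy)benzene
Product: 4 1,3-bis(methoxymethoxy)-2-(3-methylbut-2-en-1-yl)benzene, via aryllithium 3 (not isolated)
Conditions: n-BuLi, THF, 0 °C; then 1-bromo-3-methylbut-2-ene, −78 °C → rt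
Reagents that add atoms: 1-bromo-3-methylbut-2-ene (prenyl bromide), CC(C)=CCBr
Why: Directed ortho-metalation occurs at the carbon between the two chelating acetal oxygens, and the aryllithium is alkylated at the primary carbon of the allylic bromide (SN2), which places the prenyl group between the future O5 and O7.

Step 3
Reactants: 4 1,3-bis(methoxymethoxy)-2-(3-methylbut-2-en-1-yl)benzene
Product: 6 3,5-bis(methoxymethoxy)-4-(3-methylbut-2-en-1-yl)phenol, via arylboronate 5 (not isolated)
Conditions: [Ir(OMe)(cod)]2 (1.5 mol%), 4,4'-di-tert-butyl-2,2'-bipyridine (3 mol%), B2pin2, THF, 60 °C; then NaBO3·4H2O, THF/H2O, rt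
Reagents that add atoms: sodium perborate tetrahydrate, [Na+].[Na+].O[B-]1(O)OO[B-](O)(O)OO1
Why: Iridium-catalysed aromatic C–H borylation is sterically controlled and should take the only C–H without an ortho substituent, the one para to the prenyl group; perborate then oxidises the C–B bond to C–OH without touching the olefin. The product is the mirror-symmetric phenol.

Step 4
Reactants: 7 3,4-dihydroxybenzaldehyde
Product: 8 3-hydroxy-4-[(2-methylbut-3-yn-2-yl)oxy]benzaldehyde
Conditions: 3-chloro-3-methylbut-1-yne, DBU, CuCl2·2H2O (1 mol%), MeCN, 0 °C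
Reagents that add atoms: 3-chloro-3-methylbut-1-yne, C#CC(C)(C)Cl
Why: Copper-catalysed propargylic etherification of a phenoxide; with one equivalent of base only the 4-hydroxyl, made more acidic by the para formyl group, is deprotonated and alkylated.

Step 5
Reactants: 8 3-hydroxy-4-[(2-methylbut-3-yn-2-yl)oxy]benzaldehyde
Product: 10 8-hydroxy-2,2-dimethyl-2H-chromene-6-carbaldehyde, via allenylphenol 9 (not isolated)
Conditions: N,N-diethylaniline, 190 °C
Reagents that add atoms: none
Why: Aromatic propargyl Claisen rearrangement to the only free ortho carbon of O4, enolisation to the allenylphenol, then 1,5-hydrogen shift and oxa-6π electrocyclisation close ring D with the required O4'/C5' regiochemistry.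

Step 6
Reactants: 10 8-hydroxy-2,2-dimethyl-2H-chromene-6-carbaldehyde
Product: 11 8-(methoxymethoxy)-2,2-dimethyl-2H-chromene-6-carbaldehyde
Conditions: MOMCl, i-Pr2NEt, CH2Cl2, 0 °C → rt
Reagents that add atoms: chloromethyl methyl ether, COCCl
Why: O-alkylation of the remaining phenol with the α-chloro ether under amine base; the acetal matches the ring A protecting groups so that one final operation frees all three phenols.

Step 7
Reactants: 11 8-(methoxymethoxy)-2,2-dimethyl-2H-chromene-6-carbaldehyde
Product: 12 ethyl (Z)-3-hydroxy-2-[8-(methoxymethoxy)-2,2-dimethyl-2H-chromen-6-yl]prop-2-enoate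
Conditions: N2CHCO2Et, HBF4·OEt2 (10 mol%), CH2Cl2, −78 °C
Reagents that add atoms: ethyl diazoacetate, CCOC(=O)C=[N+]=[N-]
Why: Acid-catalysed aldehyde–diazoacetate homologation (a Roskamp-type reaction diverted to aryl migration): the β-hydroxy diazonium adduct loses N2 with 1,2-shift of the para-alkoxyaryl group, which migrates better than hydride, and the α-formyl ester rests as its hydrogen-bonded Z enol. At −78 °C with catalytic acid and no nucleophile present the acetal and the chromene should persist.

Step 8
Reactants: 12 ethyl (Z)-3-hydroxy-2-[8-(methoxymethoxy)-2,2-dimethyl-2H-chromen-6-yl]prop-2-enoate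
Product: 13 ethyl (E)-2-[8-(methoxymethoxy)-2,2-dimethyl-2H-chromen-6-yl]-3-[(4-methylbenzenesulfonyl)oxy]prop-2-enoate
Conditions: TsCl, N-methylimidazole (cat.), Et3N, CH2Cl2, 0 °C
Reagents that add atoms: 4-methylbenzenesulfonyl chloride, Cc1ccc(cc1)S(Cl)(=O)=O
Why: O-sulfonylation of the acidic enol of an α-formyl ester under amine conditions turns C2 into the electrophilic β-carbon of an acrylate; the non-chelated E isomer is expected, and the geometry is of no consequence.

Step 9
Reactants: 6 3,5-bis(methoxymethoxy)-4-(3-methylbut-2-en-1-yl)phenol and 13 ethyl (E)-2-[8-(methoxymethoxy)-2,2-dimethyl-2H-chromen-6-yl]-3-[(4-methylbenzenesulfonyl)oxy]prop-2-enoate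
Product: 14 ethyl (E)-3-[3,5-bis(methoxymethoxy)-4-(3-methylbut-2-en-1-yl)phenoxy]-2-[8-(methoxymethoxy)-2,2-dimethyl-2H-chromen-6-yl]prop-2-enoate
Conditions: Cs2CO3, MeCN, 40 °C
Reagents that add atoms: none
Why: Vinylic nucleophilic substitution by addition–elimination: the caesium phenoxide adds through oxygen to the β-carbon, and the α-aryl ester enolate expels sulfonate to give the more stable E aryl vinyl ether. 6 has a single free hydroxyl, so no site selectivity is needed.

Step 10
Reactants: 14 ethyl (E)-3-[3,5-bis(methoxymethoxy)-4-(3-methylbut-2-en-1-yl)phenoxy]-2-[8-(methoxymethoxy)-2,2-dimethyl-2H-chromen-6-yl]prop-2-enoate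
Product: 15 (E)-3-[3,5-bis(methoxymethoxy)-4-(3-methylbut-2-en-1-yl)phenoxy]-2-[8-(methoxymethoxy)-2,2-dimethyl-2H-chromen-6-yl]prop-2-enoic acid
Conditions: LiOH·H2O, THF/H2O, rt; then 1 M HCl to pH 4, 0 °C
Reagents that add atoms: lithium hydroxide, [Li+].[OH-]
Why: Saponification at the ester carbonyl, as is routine for 3-aryloxyacrylates; the donor-substituted, hindered β-carbon should resist hydroxide, all other groups are base-stable, and brief cold acidification to pH 4 spares the acetals.

Step 11
Reactants: 15 (E)-3-[3,5-bis(methoxymethoxy)-4-(3-methylbut-2-en-1-yl)phenoxy]-2-[8-(methoxymethoxy)-2,2-dimethyl-2H-chromen-6-yl]prop-2-enoic acid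
Product: 18 5,7-bis(methoxymethoxy)-3-[8-(methoxymethoxy)-2,2-dimethyl-2H-chromen-6-yl]-6-(3-methylbut-2-en-1-yl)-4H-chromen-4-one, via acid chloride 16 (not isolated), via acyl triflate 17 (not isolated)
Conditions: 1-chloro-N,N,2-trimethylprop-1-en-1-amine, CH2Cl2, 0 °C; then 2,6-di-tert-butyl-4-methylpyridine, AgOSO2CF3, CH2Cl2, −40 → 0 °C
Reagents that add atoms: none
Why: The α-chloroenamine converts 15 into acid chloride 16 under neutral conditions, and AgOSO2CF3 removes chloride as AgCl to give acyl triflate 17, which ionises to an acylium ion stabilised by the enol-ether oxygen (resonance form O=C=C(Ar)–CH=O+–Ar). This delocalisation lowers the C2–C3 bond order, so the E chain equilibrates with the Z form, in which the acyl carbon lies over an ortho carbon of ring A. Electrophilic aromatic substitution there (6-exo attack of the arene carbon on the acyl carbon, 6-exo-dig on the acylium ion) forms C4–C4a and closes pyranone ring C, and proton loss to the hindered pyridine gives 18. The closest known reaction type is the Friedel–Crafts ring closure of 3-aryloxyacrylic acids to chromones (the second stage of the Simonis chromone synthesis); here the reacting carbon is ortho and para to two further alkoxy groups, which is why a buffered acyl triflate at low temperature should replace hot mineral acid. Regioselectivity is secured by symmetry: the two ortho carbons of the aryloxy ring are related by the mirror plane through C8a and C6, so either closure gives the same 6-prenyl product and no 8-prenyl isomer can form. Ring B cannot compete, since attack by its ortho carbons would give a four-membered ring and the chromene olefin sits on a meta position out of reach. No stereocentre is formed. HCl never forms and CF3SO3H is taken up by the pyridine, so the prenyl group, the chromene and the acetals meet no free protic acid.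

Step 12
Reactants: 18 5,7-bis(methoxymethoxy)-3-[8-(methoxymethoxy)-2,2-dimethyl-2H-chromen-6-yl]-6-(3-methylbut-2-en-1-yl)-4H-chromen-4-one
Product: 19 gancaonin H, 5,7-dihydroxy-3-(8-hydroxy-2,2-dimethyl-2H-chromen-6-yl)-6-(3-methylbut-2-en-1-yl)-4H-chromen-4-one
Conditions: 3 M HCl (aq), MeOH, 45 °C
Reagents that add atoms: none
Why: Acid-catalysed acetal exchange with methanol removes the three methoxymethyl groups as dimethoxymethane; moderate temperature and short exposure should prevent closure of the prenyl group onto O5 or O7 and addition to the chromene olefin.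

## Compound list

1 | resorcinol | Oc1cccc(O)c1 | starting material
2 | 1,3-bis(methoxymethoxy)benzene | COCOc1cccc(OCOC)c1 | intermediate
3 | [2,6-bis(methoxymethoxy)phenyl]lithium (formed in the flask, not isolated) | [Li]c1c(OCOC)cccc1OCOC | intermediate
4 | 1,3-bis(methoxymethoxy)-2-(3-methylbut-2-en-1-yl)benzene | COCOc1cccc(OCOC)c1CC=C(C)C | intermediate
5 | 2-[3,5-bis(methoxymethoxy)-4-(3-methylbut-2-en-1-yl)phenyl]-4,4,5,5-tetramethyl-1,3,2-dioxaborolane (formed in the flask, not isolated) | COCOc1cc(cc(OCOC)c1CC=C(C)C)B1OC(C)(C)C(C)(C)O1 | intermediate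
6 | 3,5-bis(methoxymethoxy)-4-(3-methylbut-2-en-1-yl)phenol | COCOc1cc(O)cc(OCOC)c1CC=C(C)C | intermediate
7 | 3,4-dihydroxybenzaldehyde | O=Cc1ccc(O)c(O)c1 | starting material
8 | 3-hydroxy-4-[(2-methylbut-3-yn-2-yl)oxy]benzaldehyde | C#CC(C)(C)Oc1ccc(C=O)cc1O | intermediate
9 | 3,4-dihydroxy-5-(3-methylbuta-1,2-dien-1-yl)benzaldehyde (formed in the flask, not isolated) | CC(C)=C=Cc1cc(C=O)cc(O)c1O | intermediate
10 | 8-hydroxy-2,2-dimethyl-2H-chromene-6-carbaldehyde | CC1(C)C=Cc2cc(C=O)cc(O)c2O1 | intermediate
11 | 8-(methoxymethoxy)-2,2-dimethyl-2H-chromene-6-carbaldehyde | COCOc1cc(C=O)cc2C=CC(C)(C)Oc12 | intermediate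
12 | ethyl (Z)-3-hydroxy-2-[8-(methoxymethoxy)-2,2-dimethyl-2H-chromen-6-yl]prop-2-enoate | O/C=C(\C(=O)OCC)c1cc(OCOC)c2OC(C)(C)C=Cc2c1 | intermediate
13 | ethyl (E)-2-[8-(methoxymethoxy)-2,2-dimethyl-2H-chromen-6-yl]-3-[(4-methylbenzenesulfonyl)oxy]prop-2-enoate | Cc1ccc(cc1)S(=O)(=O)O/C=C(/C(=O)OCC)c1cc(OCOC)c2OC(C)(C)C=Cc2c1 | intermediate
14 | ethyl (E)-3-[3,5-bis(methoxymethoxy)-4-(3-methylbut-2-en-1-yl)phenoxy]-2-[8-(methoxymethoxy)-2,2-dimethyl-2H-chromen-6-yl]prop-2-enoate | COCOc1cc(O/C=C(/C(=O)OCC)c2cc(OCOC)c3OC(C)(C)C=Cc3c2)cc(OCOC)c1CC=C(C)C | intermediate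
15 | (E)-3-[3,5-bis(methoxymethoxy)-4-(3-methylbut-2-en-1-yl)phenoxy]-2-[8-(methoxymethoxy)-2,2-dimethyl-2H-chromen-6-yl]prop-2-enoic acid | COCOc1cc(O/C=C(/C(O)=O)c2cc(OCOC)c3OC(C)(C)C=Cc3c2)cc(OCOC)c1CC=C(C)C | intermediate
16 | (E)-3-[3,5-bis(methoxymethoxy)-4-(3-methylbut-2-en-1-yl)phenoxy]-2-[8-(methoxymethoxy)-2,2-dimethyl-2H-chromen-6-yl]prop-2-enoyl chloride (formed in the flask, not isolated) | COCOc1cc(O/C=C(/C(Cl)=O)c2cc(OCOC)c3OC(C)(C)C=Cc3c2)cc(OCOC)c1CC=C(C)C | intermediate
17 | (Z)-3-[3,5-bis(methoxymethoxy)-4-(3-methylbut-2-en-1-yl)phenoxy]-2-[8-(methoxymethoxy)-2,2-dimethyl-2H-chromen-6-yl]prop-2-enoic trifluoromethanesulfonic anhydride (formed in the flask, not isolated; in equilibrium with its E isomer and its acylium triflate ion pair) | COCOc1cc(O/C=C(\C(=O)OS(=O)(=O)C(F)(F)F)c2cc(OCOC)c3OC(C)(C)C=Cc3c2)cc(OCOC)c1CC=C(C)C | intermediate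
18 | 5,7-bis(methoxymethoxy)-3-[8-(methoxymethoxy)-2,2-dimethyl-2H-chromen-6-yl]-6-(3-methylbut-2-en-1-yl)-4H-chromen-4-one | CC(C)=CCc1c(OCOC)cc2occ(-c3cc(OCOC)c4c(c3)C=CC(C)(C)O4)c(=O)c2c1OCOC | intermediate
19 | gancaonin H, 5,7-dihydroxy-3-(8-hydroxy-2,2-dimethyl-2H-chromen-6-yl)-6-(3-methylbut-2-en-1-yl)-4H-chromen-4-one | CC(C)=CCc1c(O)cc2occ(-c3cc(O)c4c(c3)C=CC(C)(C)O4)c(=O)c2c1O | target

## Step count and least certain steps

Total step count: 12 (steps 1–3 build the ring A phenol, steps 4–8 the ring B fragment, steps 9–12 join them and finish).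
Longest linear sequence: 9 steps (steps 4 to 12, from 7).

**Step 11 (key step).** The acylium ion may be consumed by the acetal oxygens of the methoxymethyl groups or by traces of water before the E to Z isomerisation brings it over ring A. The silver salt and the triflate may also erode the acid-labile groups, so that 15 is returned or degraded. The fallback sets out from 15 and returns at 18, and it replaces the acylium ion by a Vilsmeier–Haack-type iminium electrophile made without silver or an acyl halide. 15 would be coupled with dimethylamine (a carbodiimide with 1-hydroxybenzotriazole) to give (E)-3-[3,5-bis(methoxymethoxy)-4-(3-methylbut-2-en-1-yl)phenoxy]-2-[8-(methoxymethoxy)-2,2-dimethyl-2H-chromen-6-yl]-N,N-dimethylprop-2-enamide F1. Activation with triflic anhydride and 2-fluoropyridine in CH2Cl2 at −78 to 0 °C should give an O-sulfonyl iminium ion that isomerises in the same push–pull manner and is attacked by the same symmetric ring, giving the cyclic iminium salt N-[5,7-bis(methoxymethoxy)-3-[8-(methoxymethoxy)-2,2-dimethyl-2H-chromen-6-yl]-6-(3-methylbut-2-en-1-yl)-4H-chromen-4-ylidene]-N-methylmethanaminium triflate F2. Aqueous NaHCO3 would hydrolyse F2 to 18.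

**Step 3.** Iridium hydride and boryl species may add to the prenyl olefin or move its double bond, or the olefin may bind the catalyst and stall the aromatic borylation. The fallback sets out from 2 and returns at 6, and it borylates before any olefin is present. 2 would be borylated under the same catalyst at its only unhindered C–H to give 2-[3,5-bis(methoxymethoxy)phenyl]-4,4,5,5-tetramethyl-1,3,2-dioxaborolane F3 (not isolated) and oxidised with NaBO3·4H2O to 3,5-bis(methoxymethoxy)phenol F4. F4 would be silylated (i-Pr3SiCl, imidazole) to [3,5-bis(methoxymethoxy)phenoxy]tri(propan-2-yl)silane F5. n-BuLi would lithiate F5 between the two acetal oxygens, the bulky silyloxy group shielding its own ortho positions, to give [2,6-bis(methoxymethoxy)-4-{[tri(propan-2-yl)silyl]oxy}phenyl]lithium F6. Alkylation with 1-bromo-3-methylbut-2-ene would give [3,5-bis(methoxymethoxy)-4-(3-methylbut-2-en-1-yl)phenoxy]tri(propan-2-yl)silane F7, and Bu4NF would then free 6.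

**Step 7.** The acid catalyst may exchange the methoxymethyl acetal or protonate the chromene olefin, which the diazo ester could then alkylate, and a 1,2-hydride shift to the β-keto ester may compete with aryl migration. The fallback sets out from 11 and returns at 12, and it builds the same enol by base-mediated steps only. Reductive cyanation of 11 with tosylmethyl isocyanide (t-BuOK, DME, −40 °C; then MeOH, reflux; van Leusen reaction) would give 2-[8-(methoxymethoxy)-2,2-dimethyl-2H-chromen-6-yl]acetonitrile F8. KOH in aqueous ethanol would hydrolyse F8 to 2-[8-(methoxymethoxy)-2,2-dimethyl-2H-chromen-6-yl]acetic acid F9. Ethyl iodide and K2CO3 would give ethyl 2-[8-(methoxymethoxy)-2,2-dimethyl-2H-chromen-6-yl]acetate F10, and Claisen formylation (NaH, ethyl formate, THF) would give 12.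

**Step 9.** The phenoxide may attack sulfur instead of the β-carbon, transferring the sulfonyl group and returning the enolate of 12, or the ambident, electron-rich phenoxide may react through carbon. The fallback sets out from 12 and returns at 14, and it uses an electrophile whose only electrophilic site is carbon. 12 would be converted by Appel-type deoxychlorination (PPh3, CCl4, CH2Cl2) into ethyl (E)-3-chloro-2-[8-(methoxymethoxy)-2,2-dimethyl-2H-chromen-6-yl]prop-2-enoate F11, a vinylogous acid chloride. F11 should react with 6 and Cs2CO3 in MeCN by addition–elimination to give 14.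

## Further compounds

F1 | step 11 | (E)-3-[3,5-bis(methoxymethoxy)-4-(3-methylbut-2-en-1-yl)phenoxy]-2-[8-(methoxymethoxy)-2,2-dimethyl-2H-chromen-6-yl]-N,N-dimethylprop-2-enamide | COCOc1cc(O/C=C(/C(=O)N(C)C)c2cc(OCOC)c3OC(C)(C)C=Cc3c2)cc(OCOC)c1CC=C(C)C
F2 | step 11 | N-[5,7-bis(methoxymethoxy)-3-[8-(methoxymethoxy)-2,2-dimethyl-2H-chromen-6-yl]-6-(3-methylbut-2-en-1-yl)-4H-chromen-4-ylidene]-N-methylmethanaminium trifluoromethanesulfonate | CC(C)=CCC1=C(OCOC)C=C2OC=C(c3cc(OCOC)c4OC(C)(C)C=Cc4c3)C(=[N+](C)C)C2=C1OCOC.[O-]S(=O)(=O)C(F)(F)F
F3 | step 3 | 2-[3,5-bis(methoxymethoxy)phenyl]-4,4,5,5-tetramethyl-1,3,2-dioxaborolane | COCOc1cc(OCOC)cc(c1)B1OC(C)(C)C(C)(C)O1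
F4 | step 3 | 3,5-bis(methoxymethoxy)phenol | COCOc1cc(O)cc(OCOC)c1
F5 | step 3 | [3,5-bis(methoxymethoxy)phenoxy]tri(propan-2-yl)silane | COCOc1cc(O[Si](C(C)C)(C(C)C)C(C)C)cc(OCOC)c1
F6 | step 3 | [2,6-bis(methoxymethoxy)-4-{[tri(propan-2-yl)silyl]oxy}phenyl]lithium | [Li]c1c(OCOC)cc(O[Si](C(C)C)(C(C)C)C(C)C)cc1OCOC
F7 | step 3 | [3,5-bis(methoxymethoxy)-4-(3-methylbut-2-en-1-yl)phenoxy]tri(propan-2-yl)silane | COCOc1cc(O[Si](C(C)C)(C(C)C)C(C)C)cc(OCOC)c1CC=C(C)C
F8 | step 7 | 2-[8-(methoxymethoxy)-2,2-dimethyl-2H-chromen-6-yl]acetonitrile | COCOc1cc(CC#N)cc2C=CC(C)(C)Oc12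
F9 | step 7 | 2-[8-(methoxymethoxy)-2,2-dimethyl-2H-chromen-6-yl]acetic acid | COCOc1cc(CC(O)=O)cc2C=CC(C)(C)Oc12
F10 | step 7 | ethyl 2-[8-(methoxymethoxy)-2,2-dimethyl-2H-chromen-6-yl]acetate | CCOC(=O)Cc1cc(OCOC)c2OC(C)(C)C=Cc2c1
F11 | step 9 | ethyl (E)-3-chloro-2-[8-(methoxymethoxy)-2,2-dimethyl-2H-chromen-6-yl]prop-2-enoate | Cl/C=C(/C(=O)OCC)c1cc(OCOC)c2OC(C)(C)C=Cc2c1
A1 | alternative 1 | 3-iodo-5,7-bis(methoxymethoxy)-6-(3-methylbut-2-en-1-yl)-4H-chromen-4-one | CC(C)=CCc1c(OCOC)cc2occ(I)c(=O)c2c1OCOC
A2 | alternative 1 | 2-[8-(methoxymethoxy)-2,2-dimethyl-2H-chromen-6-yl]-4,4,5,5-tetramethyl-1,3,2-dioxaborolane | COCOc1cc(cc2C=CC(C)(C)Oc12)B1OC(C)(C)C(C)(C)O1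
A3 | alternative 1 | 1-[6-hydroxy-2,4-bis(methoxymethoxy)-3-(3-methylbut-2-en-1-yl)phenyl]ethan-1-one | CC(=O)c1c(O)cc(OCOC)c(CC=C(C)C)c1OCOC
A4 | alternative 2 | 2-(3-methylbut-2-en-1-yl)benzene-1,3,5-triol | CC(C)=CCc1c(O)cc(O)cc1O
A5 | alternative 2 | 2-(8-hydroxy-2,2-dimethyl-2H-chromen-6-yl)acetic acid | OC(=O)Cc1cc(O)c2OC(C)(C)C=Cc2c1
A6 | alternative 2 | 2-(8-hydroxy-2,2-dimethyl-2H-chromen-6-yl)-1-[2,4,6-trihydroxy-3-(3-methylbut-2-en-1-yl)phenyl]ethan-1-one | CC(C)=CCc1c(O)cc(O)c(C(=O)Cc2cc(O)c3OC(C)(C)C=Cc3c2)c1O
A7 | alternative 2 | 5,7-dihydroxy-3-(8-hydroxy-2,2-dimethyl-2H-chromen-6-yl)-8-(3-methylbut-2-en-1-yl)-4H-chromen-4-one | CC(C)=CCc1c(O)cc(O)c2c(=O)c(-c3cc(O)c4OC(C)(C)C=Cc4c3)coc12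
A8 | alternative 3 | (E)-1-[6-hydroxy-2,4-bis(methoxymethoxy)-3-(3-methylbut-2-en-1-yl)phenyl]-3-[8-(methoxymethoxy)-2,2-dimethyl-2H-chromen-6-yl]prop-2-en-1-one | COCOc1cc(O)c(C(=O)/C=C/c2cc(OCOC)c3OC(C)(C)C=Cc3c2)c(OCOC)c1CC=C(C)C
A9 | alternative 3 | 1-[6-hydroxy-2,4-bis(methoxymethoxy)-3-(3-methylbut-2-en-1-yl)phenyl]-3,3-dimethoxy-2-[8-(methoxymethoxy)-2,2-dimethyl-2H-chromen-6-yl]propan-1-one (racemic) | COCOc1cc(O)c(C(=O)C(C(OC)OC)c2cc(OCOC)c3OC(C)(C)C=Cc3c2)c(OCOC)c1CC=C(C)C
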